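**Assumption:** the target has no stereocentre and its diaryl ether rotates freely, so the SMILES describes one achiral compound and no stereocontrol is needed. Starting materials 1, 3 and 7 are taken as catalogue compounds.

**Retrosynthetic overview**
1. Target 12 ⇒ global O‑demethylation of trimethyl ether 11 ⇒ Ullmann C–O disconnection of the diaryl ether into 4'‑bromoisoflavone 6 (chloro unit) and 8‑hydroxyisoflavone 10 (genistein unit).
2. Genistein unit: all three rings are taken intact from genistein 7; the C8 oxygen comes from Elbs persulfate oxidation para to the 5‑OH.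
3. Chloro unit: the pyranone ring is closed at C3–C4 by an NHC‑catalysed intramolecular crossed benzoin of keto‑aldehyde 4 (aldehyde carbon as acyl anion equivalent attacking the aryl ketone), followed by dehydration.
4. Keto‑aldehyde 4 comes from salicylaldehyde 2 and phenacyl bromide 3 by O‑alkylation (O1–C2 bond).
5. Ring order: bought arenes → pyranone of the chloro unit (the only ring built) → the two isoflavones are joined → deprotection.

**Step 1**
Reactants: 1 3-chloro-2,4-dihydroxybenzaldehyde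
Product: 2 3-chloro-2-hydroxy-4-methoxybenzaldehyde
Conditions: MeI (1.3 equiv), CsHCO3 (1.3 equiv), MeCN, 60 °C (sealed), 6 h
Reagents that add atoms: iodomethane, CI
Why: Regioselective Williamson etherification; the 2‑OH is hydrogen‑bonded to the aldehyde and flanked by Cl, so the free, more acidic 4‑OH is the one methylated under bicarbonate.

**Step 2**
Reactants: 2 3-chloro-2-hydroxy-4-methoxybenzaldehyde; 3 2-bromo-1-(4-bromophenyl)ethan-1-one
Product: 4 2-[2-(4-bromophenyl)-2-oxoethoxy]-3-chloro-4-methoxybenzaldehyde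
Conditions: K2CO3 (1.2 equiv), DMF, 0 °C → rt, 3 h; cold dilute AcOH quench
Reagents that add atoms: none
Why: Williamson etherification (SN2) of the phenoxide with the very reactive phenacyl bromide; keeping it at or below room temperature avoids the Rap–Stoermer aldol closure to a 2‑aroylbenzofuran.

**Step 3**
Reactants: 4 2-[2-(4-bromophenyl)-2-oxoethoxy]-3-chloro-4-methoxybenzaldehyde
Product: 6 3-(4-bromophenyl)-8-chloro-7-methoxy-4H-chromen-4-one, via racemic 3-hydroxychromanone 5 (not isolated)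
Conditions: 2-(pentafluorophenyl)-6,7-dihydro-5H-pyrrolo[2,1-c][1,2,4]triazol-2-ium BF4 (10 mol%), DBU (10 mol%), THF, rt, 12 h; then pyridine (6 equiv), SOCl2 (2.5 equiv), 0 °C → rt
Reagents that add atoms: none
Why: NHC‑catalysed intramolecular crossed aldehyde–ketone benzoin reaction, in which the Breslow intermediate (acyl anion equivalent) attacks the aryl ketone carbonyl in a 6‑exo closure to form C3–C4, followed by E2 dehydration of the tertiary ketol through its chlorosulfite; the C3 stereocentre of 5 forms as a racemate (achiral catalyst) and is erased by the dehydration.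

**Step 4**
Reactants: 7 genistein [5,7-dihydroxy-3-(4-hydroxyphenyl)-4H-chromen-4-one]
Product: 8 5-hydroxy-7-methoxy-3-(4-methoxyphenyl)-4H-chromen-4-one
Conditions: MeI (2.3 equiv), K2CO3 (2.5 equiv), acetone, reflux, 8 h
Reagents that add atoms: iodomethane, CI
Why: Williamson etherification of the 7‑ and 4'‑phenols; the 5‑OH is chelated to the C4 carbonyl and stays free under carbonate/acetone conditions.

**Step 5**
Reactants: 8 5-hydroxy-7-methoxy-3-(4-methoxyphenyl)-4H-chromen-4-one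
Product: 10 5,8-dihydroxy-7-methoxy-3-(4-methoxyphenyl)-4H-chromen-4-one, via aryl potassium sulfate 9 (not isolated)
Conditions: K2S2O8 (1.2 equiv), 2 M aq KOH/pyridine, 0 → 20 °C, 24 h, N2; acidify to pH 4 and remove recovered 8; then 4 M HCl, 85 °C, 1 h
Reagents that add atoms: potassium peroxodisulfate, [K+].[K+].[O-]S(=O)(=O)OOS(=O)(=O)[O-]
Why: Elbs persulfate oxidation; the 5‑phenoxide attacks peroxodisulfate through C8, its only free para position, and acid hydrolysis of the aryl sulfate gives the 5,8‑quinol, as in the classical route to 5,8‑dihydroxyflavonoids.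

**Step 6**
Reactants: 6 3-(4-bromophenyl)-8-chloro-7-methoxy-4H-chromen-4-one; 10 5,8-dihydroxy-7-methoxy-3-(4-methoxyphenyl)-4H-chromen-4-one (1.2 equiv)
Product: 11 8-[4-(8-chloro-7-methoxy-4-oxo-4H-chromen-3-yl)phenoxy]-5-hydroxy-7-methoxy-3-(4-methoxyphenyl)-4H-chromen-4-one
Conditions: CuI (10 mol%), picolinic acid (20 mol%), K3PO4 (2.5 equiv), degassed DMSO, 90 °C, 24 h, Ar
Reagents that add atoms: none
Why: Copper‑catalysed Ullmann diaryl ether synthesis with a ligand system suited to ortho‑disubstituted phenols; the 8‑phenoxide is the only nucleophilic oxygen (5‑OH chelated), the aryl bromide reacts before the aryl chloride, and oxygen is excluded to protect the quinol.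

**Step 7**
Reactants: 11 8-[4-(8-chloro-7-methoxy-4-oxo-4H-chromen-3-yl)phenoxy]-5-hydroxy-7-methoxy-3-(4-methoxyphenyl)-4H-chromen-4-one
Product: 12 Bisoflavolin H [8-[4-(8-chloro-7-hydroxy-4-oxo-4H-chromen-3-yl)phenoxy]-5,7-dihydroxy-3-(4-hydroxyphenyl)-4H-chromen-4-one]
Conditions: BBr3 (12 equiv), CH2Cl2, −78 °C → rt, 24 h; then MeOH, H2O
Reagents that add atoms: none
Why: Lewis‑acid cleavage of the three aryl methyl ethers (BBr3 demethylation); the diaryl ether, aryl chloride and chromone carbonyls are inert to BBr3.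

**Compound list**
1 | 3-chloro-2,4-dihydroxybenzaldehyde | O=Cc1ccc(O)c(Cl)c1O | starting material
2 | 3-chloro-2-hydroxy-4-methoxybenzaldehyde | COc1ccc(C=O)c(O)c1Cl | intermediate
3 | 2-bromo-1-(4-bromophenyl)ethan-1-one | O=C(CBr)c1ccc(Br)cc1 | starting material
4 | 2-[2-(4-bromophenyl)-2-oxoethoxy]-3-chloro-4-methoxybenzaldehyde | COc1ccc(C=O)c(OCC(=O)c2ccc(Br)cc2)c1Cl | intermediate
5 | 3-(4-bromophenyl)-8-chloro-3-hydroxy-7-methoxychroman-4-one (racemic, not isolated) | COc1ccc2c(c1Cl)OCC(O)(c1ccc(Br)cc1)C2=O | intermediate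
6 | 3-(4-bromophenyl)-8-chloro-7-methoxy-4H-chromen-4-one | COc1ccc2c(c1Cl)occ(-c1ccc(Br)cc1)c2=O | intermediate
7 | genistein, 5,7-dihydroxy-3-(4-hydroxyphenyl)-4H-chromen-4-one | Oc1ccc(cc1)-c1coc2cc(O)cc(O)c2c1=O | starting material
8 | 5-hydroxy-7-methoxy-3-(4-methoxyphenyl)-4H-chromen-4-one | COc1ccc(cc1)-c1coc2cc(OC)cc(O)c2c1=O | intermediate
9 | potassium 5-hydroxy-7-methoxy-3-(4-methoxyphenyl)-4-oxo-4H-chromen-8-yl sulfate (not isolated) | COc1ccc(cc1)-c1coc2c(OS(=O)(=O)[O-])c(OC)cc(O)c2c1=O.[K+] | intermediate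
10 | 5,8-dihydroxy-7-methoxy-3-(4-methoxyphenyl)-4H-chromen-4-one | COc1ccc(cc1)-c1coc2c(O)c(OC)cc(O)c2c1=O | intermediate
11 | 8-[4-(8-chloro-7-methoxy-4-oxo-4H-chromen-3-yl)phenoxy]-5-hydroxy-7-methoxy-3-(4-methoxyphenyl)-4H-chromen-4-one | COc1ccc(cc1)-c1coc2c(Oc3ccc(cc3)-c3coc4c(Cl)c(OC)ccc4c3=O)c(OC)cc(O)c2c1=O | intermediate
12 | Bisoflavolin H (achiral) | O=c1c(-c2ccc(Oc3c(O)cc(O)c4c(=O)c(-c5ccc(O)cc5)coc34)cc2)coc2c(Cl)c(O)ccc12 | target

**Step count:** 7 steps in total. The longest linear sequence is 5 steps (steps 1, 2, 3, 6, 7, from 1 to 12); the genistein branch (steps 4 and 5) joins at step 6.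

**Steps most likely to fail, with fallbacks**

Step 3 (benzoin/dehydration; the risks are Rap–Stoermer aldol of 4 and a sluggish aryl ketone acceptor). The fallback sets out from 2 and comes back at 6, using a stoichiometric acyl anion equivalent. Compound 2 is condensed with propane-1,3-dithiol (BF3·OEt2, CH2Cl2) to give 2-(3-chloro-2-hydroxy-4-methoxyphenyl)-1,3-dithiane F1. Double deprotonation (n-BuLi 2.2 equiv, TMEDA, THF, −78 → −20 °C) and C‑alkylation of the 2‑lithiodithiane with 4‑bromobenzyl bromide gives 2-(4-bromobenzyl)-2-(3-chloro-2-hydroxy-4-methoxyphenyl)-1,3-dithiane F2. PhI(OCOCF3)2 in aqueous MeCN unmasks the ketone to give 2-(4-bromophenyl)-1-(3-chloro-2-hydroxy-4-methoxyphenyl)ethan-1-one F3. DMF‑DMA (toluene, 100 °C) then adds C2 and closes the pyranone to 6.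

Step 5 (Elbs oxidation; the risks are low conversion and alkaline opening of the isoflavone). The fallback sets out from 8 and comes back at 10. Exhaustive methylation (MeI, K2CO3, DMF, 60 °C) gives 5,7-dimethoxy-3-(4-methoxyphenyl)-4H-chromen-4-one F4. Iodination (NIS, cat. TFA, MeCN), which goes to C8 once the 5‑oxygen is alkylated, gives 8-iodo-5,7-dimethoxy-3-(4-methoxyphenyl)-4H-chromen-4-one F5. Miyaura borylation (B2pin2, Pd(dppf)Cl2, KOAc, dioxane, 90 °C) gives 5,7-dimethoxy-3-(4-methoxyphenyl)-8-(4,4,5,5-tetramethyl-1,3,2-dioxaborolan-2-yl)-4H-chromen-4-one F6. Oxidation (NaBO3·4H2O, THF/H2O, rt) gives 8-hydroxy-5,7-dimethoxy-3-(4-methoxyphenyl)-4H-chromen-4-one F7. BCl3 (CH2Cl2, −20 °C) removes only the 5‑O‑methyl group peri to the carbonyl and delivers 10.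

Step 6 (Ullmann coupling; the risks are the hindered, oxidisable quinol nucleophile and hot base on two chromones). The fallback sets out from 6 (with 10) and comes back at 11, using metal‑free arylation at iodine(III) at room temperature. Pd‑catalysed borylation of 6 (B2(OH)4, XPhos‑Pd‑G2, KOAc, EtOH, 80 °C; C–Br before C–Cl) gives [4-(8-chloro-7-methoxy-4-oxo-4H-chromen-3-yl)phenyl]boronic acid F8. Boron–iodine(III) exchange with 4‑MeOC6H4I(OAc)2/BF3·OEt2 (CH2Cl2, 0 °C), then NaBF4, gives [4-(8-chloro-7-methoxy-4-oxo-4H-chromen-3-yl)phenyl](4-methoxyphenyl)iodonium tetrafluoroborate F9. The 8‑phenoxide of 10 (t‑BuOK 1 equiv, THF, 0 °C → rt) is O‑arylated by F9; the electron‑poorer aryl is transferred and the anisyl group leaves as the iodoarene, giving 11.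

**Further compounds**
F1 | step 3 | 2-(3-chloro-2-hydroxy-4-methoxyphenyl)-1,3-dithiane | COc1ccc(C2SCCCS2)c(O)c1Cl
F2 | step 3 | 2-(4-bromobenzyl)-2-(3-chloro-2-hydroxy-4-methoxyphenyl)-1,3-dithiane | COc1ccc(C2(Cc3ccc(Br)cc3)SCCCS2)c(O)c1Cl
F3 | step 3 | 2-(4-bromophenyl)-1-(3-chloro-2-hydroxy-4-methoxyphenyl)ethan-1-one | COc1ccc(C(=O)Cc2ccc(Br)cc2)c(O)c1Cl
F4 | step 5 | 5,7-dimethoxy-3-(4-methoxyphenyl)-4H-chromen-4-one | COc1ccc(cc1)-c1coc2cc(OC)cc(OC)c2c1=O
F5 | step 5 | 8-iodo-5,7-dimethoxy-3-(4-methoxyphenyl)-4H-chromen-4-one | COc1ccc(cc1)-c1coc2c(I)c(OC)cc(OC)c2c1=O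
F6 | step 5 | 5,7-dimethoxy-3-(4-methoxyphenyl)-8-(4,4,5,5-tetramethyl-1,3,2-dioxaborolan-2-yl)-4H-chromen-4-one | COc1ccc(cc1)-c1coc2c(B3OC(C)(C)C(C)(C)O3)c(OC)cc(OC)c2c1=O
F7 | step 5 | 8-hydroxy-5,7-dimethoxy-3-(4-methoxyphenyl)-4H-chromen-4-one | COc1ccc(cc1)-c1coc2c(O)c(OC)cc(OC)c2c1=O
F8 | step 6 | [4-(8-chloro-7-methoxy-4-oxo-4H-chromen-3-yl)phenyl]boronic acid | COc1ccc2c(c1Cl)occ(-c1ccc(cc1)B(O)O)c2=O
F9 | step 6 | [4-(8-chloro-7-methoxy-4-oxo-4H-chromen-3-yl)phenyl](4-methoxyphenyl)iodonium tetrafluoroborate | COc1ccc(cc1)[I+]c1ccc(cc1)-c1coc2c(Cl)c(OC)ccc2c1=O.F[B-](F)(F)F
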